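## The problem

The target is 2-(2-hydroxy-4,5-dimethoxyphenyl)-3,7,8-trimethoxy-4H-chromen-4-one (12), a flat, achiral 3-O-methylflavonol. Ring A is the benzo ring (C4a to C8a, methoxy groups at C7 and C8), ring C is the 4-pyranone (O1, C2, C3-OMe, C4=O), and ring B (C1' to C6') sits on C2 with OH at C2' and methoxy groups at C4' and C5'.

- **Oxygen differentiation.** There is no stereocentre; the task is to tell six oxygens apart. Five are methylated and one is free, and the free one (2'-OH) is not chelated to the carbonyl, so selective demethylation cannot deliver it. It has to be built in or masked throughout.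
- **A second phenol next to C2.** The 2'-OH is ortho to the C2–C1' bond. In any open-chain chalcone or 1,3-diketone precursor it competes with the ring A phenol for ring closure, which would give aurone-type products or the isomeric 6,7-dimethoxychromone. In the finished flavone it allows base-induced ring opening at C2 and reclosure through the other phenol.
- **The 3-methoxy group.** It is best brought in as a methoxyacetyl unit, not made by oxidation at C3 followed by selective methylation beside another phenol.
- **The C2–C1' bond.** It joins two electron-rich, fully oxygenated halves and is flanked by the 3-OMe and the 2'-oxygen.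
- **Sensitive groups.** C2 of the pyranone is attacked by hydroxide and alkoxide. Ring B with its free phenol is a hydroxyquinol ether that oxidises easily to a quinone, so the phenol should be unveiled last.
- **Enabling feature.** C1' is ortho to O2' and para to the 4'-methoxy group, so it is C6 of 3,4-dimethoxyphenol (6), that ring's most nucleophilic carbon. C2 is the α-carbon of ring C and becomes the electrophilic α-position of an aromatic 1-benzopyrylium ion once the C4 carbonyl oxygen is silylated. The C2–C1' bond can therefore be made between two unfunctionalised C–H positions of matched polarity, and the C4 carbonyl returns when ring C is re-aromatised.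

## Retrosynthesis

**12 from 11 (O–Si bond).** The free 2'-phenol is released last from its tert-butyldimethylsilyl ether 11, because the free ring B is the most oxidisable part of the molecule. The silyl group is not a separate protection step: it is put on in the flask of the key step, where it blocks O-attack. The forward reaction must cleave Si–O without base, so that ring C is not opened.

**11 from 9 (oxidation level of ring C).** Ring C is carried as a 2H-pyran, as in the 4-silyloxy-2H-chromene 9, and aromatised late by loss of hydride from C2 and of the silyl group from O4. This removes the only stereocentre and returns the C4 carbonyl. The oxidant must take hydride from C2 only. That C–H is the only sp3 C–H in 9 that is simultaneously benzylic to ring B, α to O1 and allylic to the enol ether.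

**9 from 7 and 8, that is from 5 and 6 (C2–C1' bond, the key cut).** This cut splits the skeleton into two halves of similar size, chromone 5 and phenol 6. Neither carries a handle at the reacting carbon, and each is available in at most two steps. The neighbouring cuts (O1–C2 or C2–C3) lead back to open-chain carbonyl precursors in which the ring B phenol must be protected and the 3-oxygen handled separately. The forward reaction has three requirements:
- the pyrylium 7 (from 5 and a silyl triflate) must react at C2 and not at C4;
- the arene 8 (6 silylated in the same flask) must react through carbon C6 and not through oxygen, C2 or C5;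
- a mild base must take the proton so that the addition cannot reverse.

**5 from 3 via 4 (O1–C2 and C2–C3 bonds).** C2 comes from a one-carbon formyl equivalent condensed onto the methylene of ketone 3. The resulting enaminone 4 closes on the only phenol present, so there is no regiochemical question. Ketone 3 already holds the 3-methoxy group.

**3 from 1 and 2 (C4–C4a bond).** Acylation of 1,2,3-trimethoxybenzene (1) with methoxyacetyl chloride (2) brings in C4 and C3 with the 3-methoxy group. Chelation-controlled demethylation ortho to the new ketone frees exactly the phenol that becomes O1. The forward reaction must cleave one aryl methyl ether out of three and leave the aliphatic one.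

## Roads not taken

**Alternative 1:** the most obvious plan cuts O1–C2 and C2–C3 at the chalcone level.
- Route: 1-(2-hydroxy-3,4-dimethoxyphenyl)ethan-1-one A1 (from 1 and acetyl chloride as in step 1) is condensed (Claisen–Schmidt) with 4,5-dimethoxy-2-(methoxymethoxy)benzaldehyde A2 (from 6 by ortho-formylation and protection) to give chalcone A3. Algar–Flynn–Oyamada oxidation with alkaline H2O2 gives flavonol A4, which is O-methylated at C3 and deprotected with acid.
- Why the chosen plan is better: this route needs a protecting group on O2' through four steps and a separate methylation for the 3-oxygen. Its ring-forming oxidation passes through intermediates in which ring B must become coplanar with ring C while flanked by the 3-oxygen and the ortho-alkoxy group, which favours diversion to aurones and dihydroflavonols. It takes about seven operations against five. The chosen plan carries the 3-methoxy group in from the start and uses the 2'-oxygen as the directing element of the bond formation.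

**Alternative 2:** the same C2–C1' cut, made by cross-coupling.
- Route: 2-iodo-3,7,8-trimethoxy-4H-chromen-4-one A5 (from 5 by metalation at C2 and iodination) is coupled (Suzuki–Miyaura, zerovalent palladium catalyst) with [2-(benzyloxy)-4,5-dimethoxyphenyl]boronic acid A6 (from 6 by bromination, benzylation, halogen–lithium exchange and borylation), followed by hydrogenolysis.
- Why the chosen plan is better: both carbons must first be functionalised, at a cost of about four extra operations, for a bond whose polarity is already present in 5 and 6. Strong base at C2 of a chromone risks ring opening. The electron-rich ortho-alkoxy boronic acid is prone to protodeboronation, and the coupling is hindered on both sides.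

**Alternative 3:** cut O1–C2 only, at an unprotected diketone.
- Route: crossed Claisen condensation of ketone 3 with methyl 2-hydroxy-4,5-dimethoxybenzoate A7 gives 1-(2-hydroxy-3,4-dimethoxyphenyl)-3-(2-hydroxy-4,5-dimethoxyphenyl)-2-methoxypropane-1,3-dione A8, which is cyclodehydrated with acid.
- Why the chosen plan is better: A8 holds two ortho-hydroxyaryl ketones. Closure through the ring A phenol gives 12, but closure through the ring B phenol gives 2-(2-hydroxy-3,4-dimethoxyphenyl)-3,6,7-trimethoxy-4H-chromen-4-one A9. The ring B phenol is the less hindered and the more electron-rich of the two (para to a methoxy group), so nothing in the structure favours 12. The chosen plan never has two free phenols beside a dicarbonyl chain.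

Key step: step 3

Remark on the chemistry: the target has no stereogenic element. The only stereocentre the route creates (C2 of compound 9) is formed racemic and is destroyed in step 4.

## Route

Step 1
Reactants: 1 1,2,3-trimethoxybenzene; 2 methoxyacetyl chloride
Product: 3 1-(2-hydroxy-3,4-dimethoxyphenyl)-2-methoxyethan-1-one
Conditions: AlCl3 (2.5 equiv), CH2Cl2, 0 °C → rt; aq. HCl work-up
Reagents that add atoms: none
Why: Friedel–Crafts acylation at C4 of 1 (ortho to one terminal methoxy group, para to the other), then in the same flask AlCl3 bridges the ketone and the ortho methoxy oxygen in a six-membered chelate and chloride removes that methyl group only; this tandem acylation and ortho-demethylation is the standard entry to 2-hydroxy-3,4-dimethoxyphenyl ketones.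

Step 2
Reactants: 3 1-(2-hydroxy-3,4-dimethoxyphenyl)-2-methoxyethan-1-one
Product: 5 3,7,8-trimethoxy-4H-chromen-4-one, via enaminone 4 (not isolated)
Conditions: Me2NCH(OMe)2 (3 equiv), toluene, 100 °C; evaporate; AcOH, 100 °C
Reagents that add atoms: N,N-dimethylformamide dimethyl acetal, COC(OC)N(C)C
Why: Aminomethylenation of the activated methylene gives the push-pull enaminone 4, whose β-carbon is attacked by the single phenol (addition–elimination, 6-endo closure of ring C) with loss of dimethylamine; this is the standard synthesis of chromones unsubstituted at C2, and the double-bond geometry of 4 is of no consequence.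

Step 3
Reactants: 5 3,7,8-trimethoxy-4H-chromen-4-one; 6 3,4-dimethoxyphenol
Product: 9 rac-tert-butyl{[2-(2-{[tert-butyl(dimethyl)silyl]oxy}-4,5-dimethoxyphenyl)-3,7,8-trimethoxy-2H-chromen-4-yl]oxy}dimethylsilane, via 4-silyloxybenzopyrylium triflate 7 (not isolated), via aryl silyl ether 8 (not isolated)
Conditions: 5, TBSOTf (1.2 equiv), ClCH2CH2Cl, 60 °C; separately 6, TBSOTf (1.05 equiv), 2,6-lutidine (2.5 equiv), CH2Cl2, 0 °C; slow addition of the first solution to the second, −20 °C → rt; aq. NaHCO3, filtration through Et3N-deactivated silica
Reagents that add atoms: tert-butyldimethylsilyl trifluoromethanesulfonate, CC(C)(C)[Si](C)(C)OS(=O)(=O)C(F)(F)F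
Why: Proposed new method: Friedel–Crafts C-arylation of a chromone-derived 4-silyloxy-1-benzopyrylium ion by a phenol silyl ether; the closest known reaction types are the additions of silyl enol ethers and allyl-metal reagents to 4-silyloxybenzopyrylium triflates made from chromones and silyl triflates, and the arylation of flavylium salts by phenols and phenol ethers. The silyl triflate silylates the most basic site of 5, the vinylogous-ester carbonyl oxygen, to give the aromatic pyrylium 7, whose acceptor orbital is largest at C2 and C4; C4 carries the silyloxy group, so addition there is hindered and reversible, and C2 is the productive site. Arene 8 attacks through its C6 (ortho to the silyloxy group, para to the 3-methoxy group), the carbon with the largest donor coefficient, whereas its C2 lies between two oxygen substituents and its C5 is activated by one ortho methoxy group only, so a single regioisomer is expected, as in the formylation and acylation of 1,2,4-trioxygenated benzenes. 2,6-Lutidine takes the proton of the Wheland intermediate, which makes the addition irreversible and protects the acid-labile enol ether of 9. Silylation of the phenol oxygen in the same flask removes the competing O-attack on C2. No ring is closed. C2 of 9 is a new stereocentre that is formed racemic and needs no control because step 4 removes it. Slow addition of 7 to an excess of 8 keeps the pyrylium concentration low, so that hydride transfer from C2–H of 9 to unreacted 7 is suppressed.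

Step 4
Reactants: 9 rac-tert-butyl{[2-(2-{[tert-butyl(dimethyl)silyl]oxy}-4,5-dimethoxyphenyl)-3,7,8-trimethoxy-2H-chromen-4-yl]oxy}dimethylsilane
Product: 11 2-(2-{[tert-butyl(dimethyl)silyl]oxy}-4,5-dimethoxyphenyl)-3,7,8-trimethoxy-4H-chromen-4-one, via 4-silyloxyflavylium salt 10 (not isolated)
Conditions: DDQ (1.2 equiv), 2,4,6-collidine (1.5 equiv), CH2Cl2, 0 °C → rt; aq. NaHCO3
Reagents that add atoms: none
Why: Dehydrogenation of a silyl enol ether to the enone by DDQ: C2–H of 9 is at once benzylic to ring B, α to O1 and allylic to the enol ether, so hydride abstraction gives the aromatic 4-silyloxyflavylium ion 10, whose silyl group is taken by the hydroquinone monoanion to leave the pyranone carbonyl; the same reaction type serves in silyl enol ether to enone conversions and in chromene to benzopyrylium oxidations, and collidine buffers the acidic hydroquinone.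

Step 5
Reactants: 11 2-(2-{[tert-butyl(dimethyl)silyl]oxy}-4,5-dimethoxyphenyl)-3,7,8-trimethoxy-4H-chromen-4-one
Product: 12 2-(2-hydroxy-4,5-dimethoxyphenyl)-3,7,8-trimethoxy-4H-chromen-4-one
Conditions: HF·pyridine, THF, 0 °C → rt
Reagents that add atoms: none
Why: Fluoride-driven cleavage of the aryl silyl ether under acidic conditions; basic desilylation is avoided because a 2'-hydroxyflavone can open at C2 and reclose through the other phenol under base, while the methyl ethers and the pyranone are inert to HF·pyridine.

## Compound list

1 | 1,2,3-trimethoxybenzene | COc1cccc(OC)c1OC | starting material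
2 | methoxyacetyl chloride | COCC(=O)Cl | starting material
3 | 1-(2-hydroxy-3,4-dimethoxyphenyl)-2-methoxyethan-1-one | COCC(=O)c1ccc(OC)c(OC)c1O | intermediate
4 | (Z)-3-(dimethylamino)-1-(2-hydroxy-3,4-dimethoxyphenyl)-2-methoxyprop-2-en-1-one | COc1ccc(C(=O)/C(OC)=C/N(C)C)c(O)c1OC | intermediate
5 | 3,7,8-trimethoxy-4H-chromen-4-one | COc1coc2c(OC)c(OC)ccc2c1=O | intermediate
6 | 3,4-dimethoxyphenol | COc1ccc(O)cc1OC | starting material
7 | 4-{[tert-butyl(dimethyl)silyl]oxy}-3,7,8-trimethoxychromenylium trifluoromethanesulfonate | COc1c[o+]c2c(OC)c(OC)ccc2c1O[Si](C)(C)C(C)(C)C.[O-]S(=O)(=O)C(F)(F)F | intermediate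
8 | tert-butyl(3,4-dimethoxyphenoxy)dimethylsilane | COc1ccc(O[Si](C)(C)C(C)(C)C)cc1OC | intermediate
9 | rac-tert-butyl{[2-(2-{[tert-butyl(dimethyl)silyl]oxy}-4,5-dimethoxyphenyl)-3,7,8-trimethoxy-2H-chromen-4-yl]oxy}dimethylsilane (racemic at C2) | COC1=C(O[Si](C)(C)C(C)(C)C)c2ccc(OC)c(OC)c2OC1c1cc(OC)c(OC)cc1O[Si](C)(C)C(C)(C)C | intermediate
10 | 4-{[tert-butyl(dimethyl)silyl]oxy}-2-(2-{[tert-butyl(dimethyl)silyl]oxy}-4,5-dimethoxyphenyl)-3,7,8-trimethoxychromenylium 2,3-dichloro-5,6-dicyano-4-hydroxyphenolate | COc1c(-c2cc(OC)c(OC)cc2O[Si](C)(C)C(C)(C)C)[o+]c2c(OC)c(OC)ccc2c1O[Si](C)(C)C(C)(C)C.[O-]c1c(Cl)c(Cl)c(O)c(C#N)c1C#N | intermediate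
11 | 2-(2-{[tert-butyl(dimethyl)silyl]oxy}-4,5-dimethoxyphenyl)-3,7,8-trimethoxy-4H-chromen-4-one | COc1cc(O[Si](C)(C)C(C)(C)C)c(-c2oc3c(OC)c(OC)ccc3c(=O)c2OC)cc1OC | intermediate
12 | 2-(2-hydroxy-4,5-dimethoxyphenyl)-3,7,8-trimethoxy-4H-chromen-4-one | COc1cc(O)c(-c2oc3c(OC)c(OC)ccc3c(=O)c2OC)cc1OC | target

## Step count and risks

Total steps: 5. Longest linear sequence: 5 (1 → 3 → 5 → 9 → 11 → 12); phenol 6 enters at step 3.

**Step 3 (key step, Proposed new method).**
- What may go wrong: C–C bond formation may be too slow, because the pyrylium is stabilised by the 7-methoxy group and the arene reacts next to a bulky silyloxy group. Hydride transfer from the product to unconsumed pyrylium may reduce part of the chromone. The enol silyl group may be lost early, giving the chromanone.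
- Fallback (known chemistry, from ketone 3 and phenol 6, returning at 12): ortho-formylation of 6 (MgCl2, Et3N, paraformaldehyde, MeCN, reflux) should give 2-hydroxy-4,5-dimethoxybenzaldehyde F1. Benzylation (BnBr, K2CO3, DMF) gives 2-(benzyloxy)-4,5-dimethoxybenzaldehyde F2. Claisen–Schmidt condensation of F2 with 3 (KOH, EtOH, rt) gives (Z)-3-[2-(benzyloxy)-4,5-dimethoxyphenyl]-1-(2-hydroxy-3,4-dimethoxyphenyl)-2-methoxyprop-2-en-1-one F3. Oxidative cyclisation (catalytic I2, DMSO, 120 °C) gives 2-[2-(benzyloxy)-4,5-dimethoxyphenyl]-3,7,8-trimethoxy-4H-chromen-4-one F4, and hydrogenolysis (H2, Pd/C, EtOAc) gives 12. This is the conventional logic and costs the protecting group the main route avoids.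

**Step 4.**
- What may go wrong: the acidic hydroquinone may protodesilylate the enol ether before hydride abstraction, leaving a chromanone that DDQ oxidises only sluggishly. Ring B may be over-oxidised.
- Fallback (from 9, returning at 11): deliberate hydrolysis of the enol ether (AcOH, THF, water, rt) gives 2-(2-{[tert-butyl(dimethyl)silyl]oxy}-4,5-dimethoxyphenyl)-3,7,8-trimethoxy-2,3-dihydro-4H-chromen-4-one F5 as a mixture of diastereomers, both centres being erased next. Dehydrogenation with catalytic I2 in DMSO at 110 °C (iodination at C3, loss of HI) gives 11. If the aryl silyl ether is lost under these conditions, the product is 12 itself.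

**Step 1.**
- What may go wrong: loss of selectivity in the ether cleavage. The aliphatic methoxy group (five-membered chelate) or the central methoxy group may be cleaved, or demethylation may be incomplete.
- Fallback (from 1 and 2, returning at 3): 2 is converted with N,O-dimethylhydroxylamine hydrochloride and Et3N into N,2-dimethoxy-N-methylacetamide F6. Compound 1 is lithiated at C4 (n-BuLi, TMEDA, THF, 0 °C) and acylated with F6 at −78 °C to give 2-methoxy-1-(2,3,4-trimethoxyphenyl)ethan-1-one F7. BCl3 (1.1 equiv, CH2Cl2, −78 → 0 °C) then cleaves only the methoxy group ortho to the carbonyl and gives 3.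

**Step 2.**
- What may go wrong: slow condensation at the methylene that carries the methoxy group, with O-methylation of the phenol by the acetal as a competing process.
- Fallback (from 3, returning at 5): Claisen formylation with ethyl formate and NaH (THF, 0 °C → rt) gives the cyclic hemiacetal 2-hydroxy-3,7,8-trimethoxy-2,3-dihydro-4H-chromen-4-one F8, which is dehydrated with HCl in AcOH to 5.

## Further compounds

F1 | step 3 | 2-hydroxy-4,5-dimethoxybenzaldehyde | COc1cc(O)c(C=O)cc1OC
F2 | step 3 | 2-(benzyloxy)-4,5-dimethoxybenzaldehyde | COc1cc(OCc2ccccc2)c(C=O)cc1OC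
F3 | step 3 | (Z)-3-[2-(benzyloxy)-4,5-dimethoxyphenyl]-1-(2-hydroxy-3,4-dimethoxyphenyl)-2-methoxyprop-2-en-1-one | COc1cc(OCc2ccccc2)c(/C=C(\OC)C(=O)c2ccc(OC)c(OC)c2O)cc1OC
F4 | step 3 | 2-[2-(benzyloxy)-4,5-dimethoxyphenyl]-3,7,8-trimethoxy-4H-chromen-4-one | COc1cc(OCc2ccccc2)c(-c2oc3c(OC)c(OC)ccc3c(=O)c2OC)cc1OC
F5 | step 4 | 2-(2-{[tert-butyl(dimethyl)silyl]oxy}-4,5-dimethoxyphenyl)-3,7,8-trimethoxy-2,3-dihydro-4H-chromen-4-one (mixture of diastereomers) | COC1C(=O)c2ccc(OC)c(OC)c2OC1c1cc(OC)c(OC)cc1O[Si](C)(C)C(C)(C)C
F6 | step 1 | N,2-dimethoxy-N-methylacetamide | COCC(=O)N(C)OC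
F7 | step 1 | 2-methoxy-1-(2,3,4-trimethoxyphenyl)ethan-1-one | COCC(=O)c1ccc(OC)c(OC)c1OC
F8 | step 2 | 2-hydroxy-3,7,8-trimethoxy-2,3-dihydro-4H-chromen-4-one (mixture of diastereomers) | COC1C(O)Oc2c(OC)c(OC)ccc2C1=O
A1 | alternative 1 | 1-(2-hydroxy-3,4-dimethoxyphenyl)ethan-1-one | CC(=O)c1ccc(OC)c(OC)c1O
A2 | alternative 1 | 4,5-dimethoxy-2-(methoxymethoxy)benzaldehyde | COCOc1cc(OC)c(OC)cc1C=O
A3 | alternative 1 | (E)-1-(2-hydroxy-3,4-dimethoxyphenyl)-3-[4,5-dimethoxy-2-(methoxymethoxy)phenyl]prop-2-en-1-one | COCOc1cc(OC)c(OC)cc1/C=C/C(=O)c1ccc(OC)c(OC)c1O
A4 | alternative 1 | 3-hydroxy-7,8-dimethoxy-2-[4,5-dimethoxy-2-(methoxymethoxy)phenyl]-4H-chromen-4-one | COCOc1cc(OC)c(OC)cc1-c1oc2c(OC)c(OC)ccc2c(=O)c1O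
A5 | alternative 2 | 2-iodo-3,7,8-trimethoxy-4H-chromen-4-one | COc1c(I)oc2c(OC)c(OC)ccc2c1=O
A6 | alternative 2 | [2-(benzyloxy)-4,5-dimethoxyphenyl]boronic acid | COc1cc(OCc2ccccc2)c(B(O)O)cc1OC
A7 | alternative 3 | methyl 2-hydroxy-4,5-dimethoxybenzoate | COC(=O)c1cc(OC)c(OC)cc1O
A8 | alternative 3 | 1-(2-hydroxy-3,4-dimethoxyphenyl)-3-(2-hydroxy-4,5-dimethoxyphenyl)-2-methoxypropane-1,3-dione | COc1ccc(C(=O)C(OC)C(=O)c2cc(OC)c(OC)cc2O)c(O)c1OC
A9 | alternative 3 | 2-(2-hydroxy-3,4-dimethoxyphenyl)-3,6,7-trimethoxy-4H-chromen-4-one | COc1ccc(-c2oc3cc(OC)c(OC)cc3c(=O)c2OC)c(O)c1OC
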